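**Assumption:** the SMILES has no descriptor for the stereogenic C8–C8'' axis, so I target the (aR) atropisomer (= M, torsion C8a–C8–C8''–C8a'' negative). The descriptor is carried in the names. The enantiomer of the acid catalyst leading to (aR) is chosen by trial, and its mirror image gives (aS) by the same steps.

## Retrosynthetic overview
1. Target ⇒ its 5,5'',7,7''-tetraisopropyl ether. The last step is four O–iPr cleavages that leave the 4'-OMe groups alone.
2. Key disconnection: the two O1–C2 (C–O) bonds of both rings C. Opening them gives a racemic biphenyl-2,2'-diol bearing two 1,3-diketone arms, and closing them under a chiral acid sets the axis.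
3. Bis-diketone ⇒ 3,3'-diacetylbiphenyl-2,2'-diol plus two 4-methoxybenzoyl chloride units (double Claisen aroylation, which brings in both rings B).
4. Biphenyl ⇒ ortho–ortho oxidative coupling of 2-hydroxy-4,6-diisopropoxyacetophenone, itself made from phloroacetophenone and 2-bromopropane.
5. Ring order: rings A and B are bought. The two rings C are formed last, one after the other in a single operation.

## Route

**Step 1**
Reactants: 1 2,4,6-trihydroxyacetophenone; 2 2-bromopropane
Product: 3 1-[2-hydroxy-4,6-di(propan-2-yloxy)phenyl]ethanone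
Conditions: 2 (2.3 equiv), K2CO3 (2.3 equiv), DMF, 65 °C, 16 h
Reagents that add atoms: 2-bromopropane, CC(C)Br
Why: Williamson ether synthesis in which the 4-OH and one ortho OH are alkylated, while the last OH is locked in a hydrogen bond to the acetyl C=O and stays free, marking the oxygen that later becomes O1.

**Step 2**
Reactants: 3 1-[2-hydroxy-4,6-di(propan-2-yloxy)phenyl]ethanone (two molecules)
Product: 4 rac-1,1'-[2,2'-dihydroxy-4,4',6,6'-tetra(propan-2-yloxy)biphenyl-3,3'-diyl]diethanone
Conditions: FeCl3·6H2O on silica gel (2.5 equiv FeCl3), adsorbed from Et2O, solvent-free, 55 °C, 20 h; EtOAc elution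
Reagents that add atoms: none
Why: Oxidative phenol coupling, established for the analogous 4,6-dimethyl ether; the chelated iron phenolate couples at C3 ortho to the OH because C5 is shielded by two isopropoxy groups, and the axis forms as a racemate.

**Step 3**
Reactants: 4 rac-diacetylbiphenyldiol; 5 4-methoxybenzoyl chloride
Product: 6 rac-1,1'-[2,2'-dihydroxy-4,4',6,6'-tetra(propan-2-yloxy)biphenyl-3,3'-diyl]bis[3-(4-methoxyphenyl)propane-1,3-dione]
Conditions: LiN(SiMe3)2 (7 equiv), THF, −78 to −10 °C; 5 (2.2 equiv), −78 °C to rt; cold 1 M HCl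
Reagents that add atoms: 4-methoxybenzoyl chloride, COc1ccc(C(=O)Cl)cc1
Why: Crossed Claisen C-aroylation of the lithium phenolate-enolate (the direct variant of the Baker–Venkataraman synthesis), where excess base deprotonates each new diketone and any O-aroylated material rearranges to the same product.

**Step 4**
Reactants: 6 rac-bis(1,3-diketone)
Product: 8 (aR)-5,5'',7,7''-tetra-O-isopropyl derivative of the target, via half-closed monoflavone diketone 7 (not isolated)
Conditions: 3,3'-bis(2,4,6-triisopropylphenyl)-1,1'-binaphthyl-2,2'-diyl N-triflylphosphoramide (10 mol %, enantiomer giving atropisomer 8), 5 Å MS, toluene (0.02 M), 60 °C, 48 h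
Reagents that add atoms: none
Why: Proposed new method: an atroposelective double cyclodehydration run as a dynamic kinetic resolution; the bifunctional P(=O)/N–H acid shuttles the proton of the free phenol next to the axis onto the ipso carbon C1 of the phloroglucinol-type ring, and this transient sp3 carbon lets the aryl–aryl bond rotate, so 6 and 7 racemise as long as one ring still has its 2-OH; the same acid activates the anisoyl C=O for attack by that phenol oxygen (O1–C2 bond) and for loss of water inside its open chiral pocket, so the matched atropisomer of 7 closes faster and the second closure fixes the axis; in 8 no phenol remains beside the axis and the basic pyranone C=O takes the proton, so the product cannot racemise by this path; the closest known reaction types are acid-catalysed cyclodehydration of 1-(2-hydroxyaryl)-1,3-diketones to flavones and chiral-phosphoric-acid-catalysed atroposelective cyclodehydrations, neither of which has been shown on a racemising biaryl phenol.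

**Step 5**
Reactants: 8 (aR)-tetraisopropyl ether
Product: 9 (aR)-target
Conditions: BCl3 (12 equiv, 1 M in CH2Cl2), CH2Cl2, −78 °C to rt, 4 h; H2O, 0 °C
Reagents that add atoms: none
Why: Lewis-acid dealkylation in which BCl3 cleaves secondary aryl isopropyl ethers (the 5-O ones assisted by chelation to C4=O) but not the unchelated 4'-methyl ethers, while boron chelation keeps ring A electron-poor and no bond at the axis is touched, so (aR) is retained.

## Compound list
1 | 2,4,6-trihydroxyacetophenone | CC(=O)c1c(O)cc(O)cc1O | starting material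
2 | 2-bromopropane | CC(C)Br | starting material
3 | 1-[2-hydroxy-4,6-di(propan-2-yloxy)phenyl]ethanone | CC(=O)c1c(O)cc(OC(C)C)cc1OC(C)C | intermediate
4 | rac-1,1'-[2,2'-dihydroxy-4,4',6,6'-tetra(propan-2-yloxy)biphenyl-3,3'-diyl]diethanone | CC(=O)c1c(O)c(-c2c(O)c(C(C)=O)c(OC(C)C)cc2OC(C)C)c(OC(C)C)cc1OC(C)C | intermediate
5 | 4-methoxybenzoyl chloride | COc1ccc(C(=O)Cl)cc1 | starting material
6 | rac-1,1'-[2,2'-dihydroxy-4,4',6,6'-tetra(propan-2-yloxy)biphenyl-3,3'-diyl]bis[3-(4-methoxyphenyl)propane-1,3-dione] | COc1ccc(C(=O)CC(=O)c2c(O)c(-c3c(O)c(C(=O)CC(=O)c4ccc(OC)cc4)c(OC(C)C)cc3OC(C)C)c(OC(C)C)cc2OC(C)C)cc1 | intermediate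
7 | 8-{2-hydroxy-4,6-diisopropoxy-3-[3-(4-methoxyphenyl)-3-oxopropanoyl]phenyl}-5,7-diisopropoxy-2-(4-methoxyphenyl)-4H-chromen-4-one (axis still labile under the reaction conditions) | COc1ccc(-c2cc(=O)c3c(OC(C)C)cc(OC(C)C)c(-c4c(O)c(C(=O)CC(=O)c5ccc(OC)cc5)c(OC(C)C)cc4OC(C)C)c3o2)cc1 | intermediate
8 | (aR)-5,5'',7,7''-tetra-O-isopropyl derivative of the target (M helicity at C8–C8'') | COc1ccc(-c2cc(=O)c3c(OC(C)C)cc(OC(C)C)c(-c4c(OC(C)C)cc(OC(C)C)c5c(=O)cc(-c6ccc(OC)cc6)oc45)c3o2)cc1 | intermediate
9 | (aR)-target (M helicity at C8–C8'') | COc1ccc(-c2cc(=O)c3c(O)cc(O)c(-c4c(O)cc(O)c5c(=O)cc(-c6ccc(OC)cc6)oc45)c3o2)cc1 | target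

## Step count and risks
Total steps: 5. Longest linear sequence: 5 (1 → 3 → 4 → 6 → 8 → 9).

**Step 4 (new method).**
- Risks: ring closure may outrun racemisation and give low ee, the basic product may buffer the acid, and the sense of induction is unknown.
- Moderate ee could be raised by recrystallising the C2-symmetric 8.
- Fallback (known chemistry): starting from 6, close both rings with an achiral acid (p-TsOH·H2O, toluene, reflux, Dean–Stark) to give the racemic tetraisopropyl ether F1.
- Separate its atropisomers by preparative HPLC on an amylose tris(3,5-dimethylphenylcarbamate) phase and assign them by CD.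
- The (aR) fraction is 8, where the route is rejoined. The (aS) half is lost.

**Step 2.**
- Risks: modest conversion, ortho–para coupling, or loss of the chelated isopropyl group on the Lewis-acidic support.
- Fallback: starting from 3, iodinate ortho to the phenol (NIS, cat. TFA, MeCN) to give 1-[2-hydroxy-3-iodo-4,6-di(propan-2-yloxy)phenyl]ethanone F2.
- Dimerise F2 in a one-pot Miyaura borylation/Suzuki coupling (B2pin2 0.55 equiv, Pd(OAc)2, SPhos, K3PO4, dioxane/H2O, 90 °C).
- This proceeds through the pinacol boronate F3, made in the flask, and rejoins the route at 4.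

**Step 3.**
- Risks: incomplete second aroylation or over-acylation of the hindered bis-enolate.
- Fallback: starting from 4, use the stepwise Baker–Venkataraman sequence. O-aroylate both phenols (NaH, 5, THF, 0 °C to rt) and isolate the bis(4-methoxybenzoate) F4.
- Induce the intramolecular O-to-C acyl shift with KOtBu in THF, which rejoins the route at 6.

## Further compounds
F1 | step 4 | rac-5,5'',7,7''-tetra-O-isopropyl derivative of the target | COc1ccc(-c2cc(=O)c3c(OC(C)C)cc(OC(C)C)c(-c4c(OC(C)C)cc(OC(C)C)c5c(=O)cc(-c6ccc(OC)cc6)oc45)c3o2)cc1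
F2 | step 2 | 1-[2-hydroxy-3-iodo-4,6-di(propan-2-yloxy)phenyl]ethanone | CC(=O)c1c(O)c(I)c(OC(C)C)cc1OC(C)C
F3 | step 2 | 1-[2-hydroxy-4,6-di(propan-2-yloxy)-3-(4,4,5,5-tetramethyl-1,3,2-dioxaborolan-2-yl)phenyl]ethanone | CC(=O)c1c(O)c(B2OC(C)(C)C(C)(C)O2)c(OC(C)C)cc1OC(C)C
F4 | step 3 | rac-3,3'-diacetyl-4,4',6,6'-tetra(propan-2-yloxy)biphenyl-2,2'-diyl bis(4-methoxybenzoate) | CC(=O)c1c(OC(=O)c2ccc(OC)cc2)c(-c2c(OC(=O)c3ccc(OC)cc3)c(C(C)=O)c(OC(C)C)cc2OC(C)C)c(OC(C)C)cc1OC(C)C
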